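If doubling second substrate was to pay, part of each turnover had to be spent waiting for it, so I went looking for that part.

| flask | starting material | second substrate | free enzyme | remark |
|---|---|---|---|---|
| alder | 0.20 M | 1.3 equiv | 0.005 mol% | run made earlier |
| elm | 0.20 M | 1.3 equiv | 0.02 mol% | run made earlier |
| flask | 0.20 M | 1.30 equiv | 0.01 mol% |  |

| run | time / h | target / % |
|---|---|---|
| alder | 1.33 | 1.9 |
| alder | 4.00 | 5.3 |
| alder | 8.00 | 10.3 |
| alder | 10.0 | 13.7 |
| alder | 15.0 | 19.6 |
| alder | 20.0 | 26.0 |
| elm | 3.00 | 15.7 |
| elm | 6.00 | 31.3 |
| elm | 10.0 | 49.9 |
| elm | 12.0 | 59.6 |
| elm | 15.0 | 72.6 |
| elm | 20.0 | 90.6 |

(each reading ± 0.3 percentage points)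

- apparent order in second substrate when 5.0% of the starting material are converted (percent change of the rate of making target for one percent more second substrate charged)
- apparent order in free enzyme when 5.0% of the starting material are converted (percent change of the rate of making target for one percent more free enzyme charged)
- factor on the rate of making target when 5.0% of the starting material are converted if second substrate is charged twice over

- the earlier runs were read with a standard deviation of 0.3 percentage points
- reactions considered so far: starting material + free enzyme <-> first complex; first complex -> loaded enzyme + first product; second substrate + loaded enzyme <-> second complex; second complex -> free enzyme + target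
- no earlier run changes the charge of second substrate; that part of a forecast is a guess

1. I took the enzyme first. The alder run made 0.0132 h⁻¹ of the charge early on, and the elm run made 0.0523 h⁻¹. Across those two loadings the order in free enzyme came to 0.991. Two loadings are thin evidence, but I committed to it.

2. I split the time per turnover into a constant part, a part going as the inverse of starting material left, and a part going as the inverse of second substrate left. In the elm run this time had grown by 45.4% near 81.6% conversion. If second substrate carried that growth by itself, its share at 5.0% was 0.287.

3. But that assumed the thinning of starting material took no part in the growth. So I tested the middle of the elm run, near 45.5% conversion. Second substrate by itself predicted growth of 13.7%. Starting material by itself predicted 8.08%. The readings gave 11.0%, which put the weight on second substrate at 0.510.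

4. So 0.146 was my waiting share, the part of the time per turnover at 5.0% conversion that goes as the inverse of second substrate left. I took this share as my estimate of the apparent order in second substrate. The scatter leaves it rough, so I kept the span from zero to 0.287. Doubling the charge shrinks that part, which gave a factor of 1.08.

The forecast gave an order of 0.06 in second substrate, lower than my share, an order of 1 in free enzyme and a doubling factor of 1.03, and said “The second-substrate term is therefore small”.

The flask gave an order of 0.15 in second substrate, 1.0 in free enzyme, and a doubling factor of 1.08.

    starting material + free enzyme ⇌ first complex (K = 110 L mol⁻¹, k = 98000 L mol⁻¹ h⁻¹)
    first complex → loaded enzyme + first product (k = 350 h⁻¹)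
    second substrate + loaded enzyme ⇌ second complex (K = 9.40 L mol⁻¹, k = 9000 L mol⁻¹ h⁻¹)
    second complex → free enzyme + target (k = 4900 h⁻¹)

When 5.0% of the starting material was converted, the flask's order in second substrate, 0.15, stood close to the share of catalyst held as loaded enzyme, 14.0%, and that share was larger than the second complex's 5.39%. Carried forward with my weight, the waiting share gave a rate ratio of 0.647 at 36.5 h against the rate at 5.0%, and the flask gave 0.66.

The data were computed for substances that don't exist; noise was put on by code.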